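**Retrosynthetic overview**
1. Feature: on ring B (the phenol ring; C1' OH, C2' ether oxygen, Br at C3', C5' and C6') the bromines at C3' and C5' lie ortho and para to the ether carbon C2' and meta to the hydroxyl. Phenol bromination cannot place them there, but two nitro groups can stand there first and be exchanged for bromine later.
2. C6'–Br is disconnected last (ortho-bromination of the free phenol); before that the C1' hydroxyl is carried as an isopropyl ether.
3. C3'–Br and C5'–Br are disconnected together to a ring B 1,3-diamine (double Sandmeyer bromination), which goes back to a 2,4-dinitroaryl ether.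
4. The diaryl ether bond C2'–O is disconnected by nitro-activated substitution: 2-chloro-1-isopropoxy-3,5-dinitrobenzene (from 2-isopropoxyphenol) plus 3,5-dibromo-2-methoxyphenol (ring A, from 3,5-dibromosalicylaldehyde by O-methylation and Baeyer–Villiger oxidation).
5. No ring is formed; both benzene rings are bought.

Key step: step 7

Remark on the chemistry: the target has no stereocentre, so the route only has to place substituents on two purchased benzene rings.

**Step 1**
Reactants: 1 2-isopropoxyphenol
Product: 2 2-isopropoxy-4,6-dinitrophenol
Conditions: HNO3 (fuming, 2.5 equiv), AcOH, 0 → 20 °C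
Reagents that add atoms: nitric acid, O[N+](=O)[O-]
Why: Electrophilic aromatic nitration in which the free hydroxyl directs the two nitro groups to its para (C4) and ortho (C6) positions, the second nitro group entering the one remaining site that is ortho/para to OH and meta to the first nitro group, while the secondary alkyl ether should survive cold HNO3/AcOH.

**Step 2**
Reactants: 2 2-isopropoxy-4,6-dinitrophenol
Product: 3 2-chloro-1-isopropoxy-3,5-dinitrobenzene
Conditions: POCl3 (3 equiv), PhNEt2 (1.2 equiv), 90 °C
Reagents that add atoms: phosphoryl chloride, O=P(Cl)(Cl)Cl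
Why: Chlorodehydroxylation of a 2,4-dinitrophenol, in which the aryl dichlorophosphate formed first is displaced by chloride through addition–elimination at the carbon activated by the ortho and para nitro groups (the reaction type that turns picric acid into picryl chloride), the amine base trapping HCl so that the isopropyl ether is spared.

**Step 3**
Reactants: 4 3,5-dibromosalicylaldehyde
Product: 5 3,5-dibromo-2-methoxybenzaldehyde
Conditions: MeI, K2CO3, DMF, 40 °C
Reagents that add atoms: iodomethane, CI
Why: Williamson O-methylation of an acidic, ortho-disubstituted phenoxide with an unhindered methyl electrophile.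

**Step 4**
Reactants: 5 3,5-dibromo-2-methoxybenzaldehyde
Product: 7 3,5-dibromo-2-methoxyphenol, via aryl formate 6 (not isolated)
Conditions: mCPBA, CH2Cl2, 40 °C; aq. NaHCO3 wash; then K2CO3 (cat.), MeOH, 20 °C
Reagents that add atoms: 3-chloroperoxybenzoic acid (mCPBA), OOC(=O)c1cccc(Cl)c1
Why: Baeyer–Villiger oxidation of an ortho-methoxybenzaldehyde, in which the alkoxy-substituted aryl group migrates in the Criegee intermediate to give the aryl formate, which is cleaved by base-catalysed methanolysis to the phenol.

**Step 5**
Reactants: 3 2-chloro-1-isopropoxy-3,5-dinitrobenzene; 7 3,5-dibromo-2-methoxyphenol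
Product: 8 1,5-dibromo-3-(2-isopropoxy-4,6-dinitrophenoxy)-2-methoxybenzene
Conditions: K2CO3, DMF, 20 → 50 °C
Reagents that add atoms: none
Why: Nucleophilic aromatic substitution (addition–elimination through a Meisenheimer complex) of the phenoxide of 7 at the chlorine-bearing carbon, which is activated by one ortho and one para nitro group, whereas the isopropoxy group is meta to both nitro groups and the aryl bromides of ring A are unactivated.

**Step 6**
Reactants: 8 1,5-dibromo-3-(2-isopropoxy-4,6-dinitrophenoxy)-2-methoxybenzene
Product: 9 4-(3,5-dibromo-2-methoxyphenoxy)-5-isopropoxybenzene-1,3-diamine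
Conditions: Fe powder, AcOH/EtOH, 70 °C
Reagents that add atoms: none
Why: Béchamp-type dissolving-metal reduction of both nitro groups, which leaves aryl bromides and the diaryl ether untouched where catalytic hydrogenation would risk debromination; the air-sensitive diamine is used directly.

**Step 7**
Reactants: 9 4-(3,5-dibromo-2-methoxyphenoxy)-5-isopropoxybenzene-1,3-diamine
Product: 11 1,5-dibromo-2-(3,5-dibromo-2-methoxyphenoxy)-3-isopropoxybenzene, via bis-diazonium dibromide 10 (not isolated)
Conditions: t-BuONO (3 equiv), CuBr2 (2.5 equiv), MeCN, slow addition of 9 at 0 °C, then 60 °C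
Reagents that add atoms: copper dibromide, [Cu+2].[Br-].[Br-] (both new bromines of 11); tert-butyl nitrite, CC(C)(C)ON=O (outer nitrogen of each diazonium group of 10, lost as N2)
Why: tert-Butyl nitrite nitrosates each amino group and loss of water gives the arenediazonium ion; monovalent copper formed in situ from CuBr2 transfers an electron, N2 leaves, and the aryl radical takes bromine from divalent copper bromide, which forms the C3'–Br and C5'–Br bonds at the carbons that carried nitrogen. The closest known reaction type is the aprotic Sandmeyer bromination of anilines with alkyl nitrite and CuBr2, here run twice on one ring. No ring closes and no stereocentre is formed. The step needs complete bis-diazotization without azo or triazene coupling of the electron-rich meta-diamine and without ring bromination at C4' or C6' by CuBr2. Slow addition of 9 into excess nitrite and CuBr2 should secure this, since each amino group is diazotized and consumed as it arrives and the first diazonium or bromo substituent deactivates the ring towards coupling. The positions of the two bromines are fixed by ipso replacement, so the ortho/para pattern set by the nitro groups in step 1 is carried over unchanged.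

**Step 8**
Reactants: 11 1,5-dibromo-2-(3,5-dibromo-2-methoxyphenoxy)-3-isopropoxybenzene
Product: 12 3,5-dibromo-2-(3,5-dibromo-2-methoxyphenoxy)phenol
Conditions: BCl3 (1 M in CH2Cl2, 2 equiv), CH2Cl2, −78 → 0 °C; H2O
Reagents that add atoms: none
Why: Lewis-acid cleavage of a secondary alkyl aryl ether, in which BCl3 coordinates the ether oxygen and the isopropyl group leaves as 2-chloropropane at a temperature where a methyl aryl ether lacking a chelating carbonyl should stay intact.

**Step 9**
Reactants: 12 3,5-dibromo-2-(3,5-dibromo-2-methoxyphenoxy)phenol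
Product: 13 2,3,5-tribromo-6-(3,5-dibromo-2-methoxyphenoxy)phenol (target)
Conditions: NBS (1.05 equiv), i-Pr2NH (10 mol %), CH2Cl2, 0 → 20 °C
Reagents that add atoms: N-bromosuccinimide, O=C1CCC(=O)N1Br
Why: Amine-catalysed ortho-bromination of a phenol, in which the N-bromoamine hydrogen-bonded to the hydroxyl delivers bromine to C6', the only free ortho position, while the para position C4' is flanked by two bromines and ring A is deactivated and carries no free hydroxyl.

**Compound list**
1 | 2-isopropoxyphenol | CC(C)Oc1ccccc1O | starting material
2 | 2-isopropoxy-4,6-dinitrophenol | CC(C)Oc1cc(cc(c1O)[N+](=O)[O-])[N+](=O)[O-] | intermediate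
3 | 2-chloro-1-isopropoxy-3,5-dinitrobenzene | CC(C)Oc1cc(cc(c1Cl)[N+](=O)[O-])[N+](=O)[O-] | intermediate
4 | 3,5-dibromosalicylaldehyde (3,5-dibromo-2-hydroxybenzaldehyde) | O=Cc1cc(Br)cc(Br)c1O | starting material
5 | 3,5-dibromo-2-methoxybenzaldehyde | COc1c(Br)cc(Br)cc1C=O | intermediate
6 | 3,5-dibromo-2-methoxyphenyl formate | COc1c(Br)cc(Br)cc1OC=O | intermediate
7 | 3,5-dibromo-2-methoxyphenol | COc1c(Br)cc(Br)cc1O | intermediate
8 | 1,5-dibromo-3-(2-isopropoxy-4,6-dinitrophenoxy)-2-methoxybenzene | COc1c(Br)cc(Br)cc1Oc1c(OC(C)C)cc(cc1[N+](=O)[O-])[N+](=O)[O-] | intermediate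
9 | 4-(3,5-dibromo-2-methoxyphenoxy)-5-isopropoxybenzene-1,3-diamine | COc1c(Br)cc(Br)cc1Oc1c(N)cc(N)cc1OC(C)C | intermediate
10 | 4-(3,5-dibromo-2-methoxyphenoxy)-5-isopropoxybenzene-1,3-bis(diazonium) dibromide | COc1c(Br)cc(Br)cc1Oc1c([N+]#N)cc([N+]#N)cc1OC(C)C.[Br-].[Br-] | intermediate
11 | 1,5-dibromo-2-(3,5-dibromo-2-methoxyphenoxy)-3-isopropoxybenzene | COc1c(Br)cc(Br)cc1Oc1c(Br)cc(Br)cc1OC(C)C | intermediate
12 | 3,5-dibromo-2-(3,5-dibromo-2-methoxyphenoxy)phenol | COc1c(Br)cc(Br)cc1Oc1c(Br)cc(Br)cc1O | intermediate
13 | 2,3,5-tribromo-6-(3,5-dibromo-2-methoxyphenoxy)phenol | COc1c(Br)cc(Br)cc1Oc1c(Br)cc(Br)c(Br)c1O | target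

**Total step count:** 9
**Longest linear sequence:** 7 steps (steps 1, 2, 5, 6, 7, 8, 9 from 1; the branch from 4 through steps 3, 4, 5–9 is equally long)

**Steps most likely to fail**

Step 7 (double Sandmeyer). The first diazonium ion may couple with diamine that has not yet reacted (azo or triazene formation), CuBr2 may brominate the electron-rich diamine ring before diazotization, and part of the material may lose N2 with hydrogen in place of bromine. The fallback exchanges the two nitrogens one after the other, so that no free amino group ever sits on an activated ring beside a diazonium ion; it sets out from 8 and comes back at 11. NaHS in MeOH/H2O at 60 °C (Zinin reduction) should reduce one nitro group, by the usual preference the one ortho to the ether oxygen, to give 2-(3,5-dibromo-2-methoxyphenoxy)-3-isopropoxy-5-nitroaniline F1. Treatment with t-BuONO and CuBr2 in MeCN converts it, through 2-(3,5-dibromo-2-methoxyphenoxy)-3-isopropoxy-5-nitrobenzenediazonium bromide F2, into 1-bromo-2-(3,5-dibromo-2-methoxyphenoxy)-3-isopropoxy-5-nitrobenzene F3. Fe powder in AcOH then gives 3-bromo-4-(3,5-dibromo-2-methoxyphenoxy)-5-isopropoxyaniline F4, and a second t-BuONO/CuBr2 treatment, through 3-bromo-4-(3,5-dibromo-2-methoxyphenoxy)-5-isopropoxybenzenediazonium bromide F5, gives 11. The order in which the two nitro groups are exchanged does not matter for 11.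

Step 1 (dinitration). Nitric acid may oxidise the electron-rich alkoxyphenol to quinones and tar, or attack ipso at the isopropoxy carbon with loss of the alkyl group, before the second nitro group is in place. The fallback brings in the first nitrogen with a non-oxidising electrophile and nitrates only a deactivated ring; it sets out from 1 and comes back at 2. Nitrosation with NaNO2 in aqueous AcOH at 0 °C should go para to the hydroxyl and give 2-isopropoxy-4-nitrosophenol F6. Dilute HNO3 at 20–30 °C oxidises the nitroso group to give 2-isopropoxy-4-nitrophenol F7. A single nitration of this deactivated phenol with HNO3 in AcOH, ortho to the hydroxyl, then gives 2.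

Step 2 (chlorodehydroxylation). Chloride may displace the phosphate only slowly at a carbon flanked by isopropoxy and nitro groups, and hot acidic phosphoryl chloride may strip the isopropyl group. The fallback activates the phenol as a sulfonate under mild basic conditions and brings in chloride in a separate substitution; it sets out from 2 and comes back at 3. TsCl and Et3N in CH2Cl2 give 2-isopropoxy-4,6-dinitrophenyl 4-methylbenzenesulfonate F8. LiCl in DMF at 80 °C then displaces the sulfonate at the nitro-activated carbon by addition–elimination to give 3; chloride attack at sulfur only regenerates TsCl and the phenoxide, so the material should drain through the carbon pathway.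

**Further compounds**
F1 | step 7 | 2-(3,5-dibromo-2-methoxyphenoxy)-3-isopropoxy-5-nitroaniline | COc1c(Br)cc(Br)cc1Oc1c(N)cc(cc1OC(C)C)[N+](=O)[O-]
F2 | step 7 | 2-(3,5-dibromo-2-methoxyphenoxy)-3-isopropoxy-5-nitrobenzenediazonium bromide | COc1c(Br)cc(Br)cc1Oc1c([N+]#N)cc(cc1OC(C)C)[N+](=O)[O-].[Br-]
F3 | step 7 | 1-bromo-2-(3,5-dibromo-2-methoxyphenoxy)-3-isopropoxy-5-nitrobenzene | COc1c(Br)cc(Br)cc1Oc1c(Br)cc(cc1OC(C)C)[N+](=O)[O-]
F4 | step 7 | 3-bromo-4-(3,5-dibromo-2-methoxyphenoxy)-5-isopropoxyaniline | COc1c(Br)cc(Br)cc1Oc1c(Br)cc(N)cc1OC(C)C
F5 | step 7 | 3-bromo-4-(3,5-dibromo-2-methoxyphenoxy)-5-isopropoxybenzenediazonium bromide | COc1c(Br)cc(Br)cc1Oc1c(Br)cc([N+]#N)cc1OC(C)C.[Br-]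
F6 | step 1 | 2-isopropoxy-4-nitrosophenol | CC(C)Oc1cc(N=O)ccc1O
F7 | step 1 | 2-isopropoxy-4-nitrophenol | CC(C)Oc1cc(ccc1O)[N+](=O)[O-]
F8 | step 2 | 2-isopropoxy-4,6-dinitrophenyl 4-methylbenzenesulfonate | Cc1ccc(cc1)S(=O)(=O)Oc1c(OC(C)C)cc(cc1[N+](=O)[O-])[N+](=O)[O-]
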